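**Strategy.** The C4–aryl bond between the two isoflavans is made last, by SN1 arylation of an isoflavan-4-ol (unit 1) with the (R)-isoflavan (unit 2). The pyran ring of unit 1 (O1, C2, C3, C4, C4a, C8a) is not closed directly: it arises by one-carbon ring expansion of the furanone ring of an aurone. BF3 opens the spiro-epoxide of the aurone at its benzylic carbon, the acyl carbon shifts from the spiro carbon to that carbon, and a 3-aryl-4-hydroxycoumarin results. The step exploits that C3 carries the electron-rich ring B and lies between the O-bound C2 and the ring-A-bound C4, exactly like the exocyclic benzylic carbon of an aurone.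

Key step: step 5

Remark: the target is read as (3R,4S), 3,4-trans, in the 3,4-diarylchroman (unit 1: benzo ring A, aryl ring B at C3) and (3R) in the 3-arylchroman (unit 2: benzo ring C, aryl ring D with C1 on the chroman, OMe at C3, oxygen at C5). The antipodes of the chiral reagent (step 7) and catalyst (step 11) are assigned by analogy with simple models and would be confirmed on the first run.

**Unit 1 (electrophile)**

Step 1
Reactants: 1 6-hydroxy-1-benzofuran-3(2H)-one
Product: 2 6-(benzyloxy)-1-benzofuran-3(2H)-one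
Conditions: BnBr (1.05 equiv), K2CO3, DMF, rt
Reagents that add atoms: benzyl bromide, BrCc1ccccc1
Why: Williamson etherification; the phenol is far more acidic than the C2 methylene, so with a weak base O-benzylation should outrun C-alkylation.

Step 2
Reactants: 3 2,3-dihydroxy-4-methoxybenzaldehyde
Product: 4 2,3-bis(benzyloxy)-4-methoxybenzaldehyde
Conditions: BnBr (2.3 equiv), K2CO3, DMF, 60 °C
Reagents that add atoms: benzyl bromide, BrCc1ccccc1
Why: double Williamson etherification; warming should be enough to alkylate the hydrogen-bonded 2-OH as well.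

Step 3
Reactants: 2 6-(benzyloxy)benzofuranone; 4 bis(benzyloxy) aldehyde
Product: 5 (Z)-aurone
Conditions: KOH (0.5 equiv), MeOH, rt
Reagents that add atoms: none
Why: aldol (Claisen–Schmidt) condensation at the C2 methylene followed by E1cB dehydration should give the conjugated aurone, the Z isomer being the thermodynamic one.

Step 4
Reactants: 5 (Z)-aurone
Product: 6 aurone epoxide (racemic spiro-oxirane)
Conditions: 30% H2O2, NaOH (aq., cat.), MeOH–CH2Cl2, 0 °C → rt
Reagents that add atoms: hydrogen peroxide, OO
Why: Weitz–Scheffer nucleophilic epoxidation of the enone; the configuration of the oxirane is immaterial because both of its carbons lose their stereochemistry in step 5.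

Step 5
Reactants: 6 aurone epoxide
Product: 8 3-aryl-4-hydroxycoumarin, via chromane-2,4-dione tautomer 7 (not isolated)
Conditions: BF3·OEt2 (0.3 equiv), CH2Cl2, −20 → 0 °C
Reagents that add atoms: none
Why: BF3 coordinates the oxirane oxygen and the benzylic C–O bond ionises to a cation stabilised by ring B (para-OMe, ortho-OBn); the acyl carbon (C3 of the benzofuranone) then migrates from the spiro carbon to this cation while the spiro carbon collapses to the lactone carbonyl, and dione 7 enolises to 8. The closest known reaction type is the Lewis-acid rearrangement of α,β-epoxy ketones by 1,2-acyl shift (semipinacol type), familiar from chalcone epoxides on the way to isoflavones and from aurone epoxides. No ring is closed by cyclisation: the six-membered pyranone arises from the five-membered furanone by a 1,2-shift that inserts the ring-B-bearing carbon between C2 and the former ketone carbon. No stereocenter is created, since the inserted carbon (the future C3) ends as an enol carbon, so the epoxide can be used as its racemate. The step needs benzylic rather than spiro C–O cleavage and acyl rather than aryloxy migration: the electron-rich ring B secures the first, and the high migratory aptitude of acyl together with the gain of an ester carbonyl secures the second.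

Step 6
Reactants: 8 3-aryl-4-hydroxycoumarin
Product: 9 isoflav-3-ene (3-aryl-2H-chromene)
Conditions: BH3·THF (3 equiv), THF, 0 °C → rt; aq. HCl work-up
Reagents that add atoms: none
Why: borane reduction of the vinylogous acid, a known conversion of 3-aryl-4-hydroxycoumarins into isoflav-3-enes: the lactone carbonyl is reduced to CH2 and the C4 oxygen is lost by hydroboration–elimination at the enol borate stage, while benzyl ethers are inert.

Step 7
Reactants: 9 isoflav-3-ene
Product: 11 (3R,4S)-trans-isoflavan-4-ol, via alkyl(isopinocampheyl)borane 10 (not isolated)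
Conditions: IpcBH2 [from (−)-α-pinene] (1.2 equiv), THF, −25 °C; then NaOH, 30% H2O2, 0 °C
Reagents that add atoms: hydrogen peroxide, OO
Why: Brown asymmetric hydroboration–oxidation; boron should add to the less substituted C4 and hydrogen to C3 on the same face (hence the 3,4-trans alcohol after retentive oxidation), and the isopinocampheyl group selects the alkene face, which sets C3 (R), this antipode being chosen by analogy with 1-arylcycloalkenes.

**Unit 2 (nucleophile)**

Step 8
Reactants: 12 3-bromo-5-methoxyphenol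
Product: 13 (3-bromo-5-methoxyphenoxy)triisopropylsilane
Conditions: TIPSCl, imidazole, DMF, rt
Reagents that add atoms: chlorotriisopropylsilane, CC(C)[Si](Cl)(C(C)C)C(C)C
Why: silylation of the phenol; the bulky silyl ether keeps the oxygen a donor and will later shield both positions ortho to it.

Step 9
Reactants: 14 7-hydroxychroman-4-one
Product: 15 4-oxochroman-7-yl pivalate
Conditions: PivCl, Et3N, DMAP (cat.), CH2Cl2, 0 °C → rt
Reagents that add atoms: pivaloyl chloride, CC(C)(C)C(Cl)=O
Why: O-acylation; the ester should survive steps 10–13 and deactivates ring C towards electrophiles in step 13.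

Step 10
Reactants: 15 chromanone pivalate; 13 aryl bromide
Product: 16 racemic isoflavanone
Conditions: Pd(OAc)2 (3 mol %), XPhos (6 mol %), K3PO4, toluene, 90 °C
Reagents that add atoms: none
Why: palladium-catalysed ketone α-arylation; the weak phosphate base spares the pivalate, and the more acidic monoarylated product should resist a second arylation.

Step 11
Reactants: 16 racemic isoflavanone
Product: 17 (3R,4R)-cis-isoflavan-4-ol
Conditions: RuCl(p-cymene)[(R,R)-TsDPEN] (2 mol %), HCO2H–Et3N (5:2), EtOAc, 40 °C
Reagents that add atoms: none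
Why: Noyori-type asymmetric transfer hydrogenation with dynamic kinetic resolution; C3 epimerises through the enol under the amine base while the catalyst reduces one ketone enantiomer from the face anti to the aryl group, which should set C3 (R) and C4 (R), cis.

Step 12
Reactants: 17 cis-isoflavan-4-ol
Product: 18 (R)-isoflavan
Conditions: H2 (3 bar), Pd/C (10 wt %), AcOH, 40 °C
Reagents that add atoms: none
Why: hydrogenolysis of the benzylic C4–O bond; C3 is not involved, so its configuration is kept, and the pivalate and silyl ether should survive.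

**Union and deprotection**

Step 13
Reactants: 11 trans-isoflavan-4-ol; 18 (R)-isoflavan
Product: 20 protected dimer, via chroman-4-ylium cation 19 (not isolated)
Conditions: TfOH (5 mol %), HFIP–CH2Cl2 (1:4), −30 °C; 18 (3 equiv), 11 added slowly
Reagents that add atoms: none
Why: SN1 Friedel–Crafts alkylation (the biomimetic 4-arylation of isoflavan-4-ols): cation 19, stabilised by the para-benzyloxy group and O1 of ring A, should be attacked by C2 of ring D, the only position activated by both oxygen donors and not flanked by the silyl ether (ring C is deactivated by the pivalate), from the face anti to ring B, which sets C4 (S, 3,4-trans) while C3 is untouched.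

Step 14
Reactants: 20 protected dimer
Product: 21 tris(benzyl) ether
Conditions: KOH, MeOH–THF–H2O, 50 °C, argon; aq. HCl work-up
Reagents that add atoms: none
Why: saponification of the aryl pivalate and hydroxide cleavage of the aryl silyl ether (phenoxide leaving groups); benzyl ethers and the three stereocenters are inert to base.

Step 15
Reactants: 21 tris(benzyl) ether
Product: 22 target CNP0227211.1
Conditions: H2 (1 bar), Pd/C (10 wt %), THF–MeOH, rt
Reagents that add atoms: none
Why: hydrogenolysis of the three benzyl ethers; the diarylmethine C–C bonds and the aryl alkyl ethers should not be cleaved under these mild conditions.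

**Compound list**

1 | 6-hydroxy-1-benzofuran-3(2H)-one | O=C1COc2cc(O)ccc21 | starting material
2 | 6-(benzyloxy)-1-benzofuran-3(2H)-one | O=C1COc2cc(OCc3ccccc3)ccc21 | intermediate
3 | 2,3-dihydroxy-4-methoxybenzaldehyde | COc1ccc(C=O)c(O)c1O | starting material
4 | 2,3-bis(benzyloxy)-4-methoxybenzaldehyde | COc1ccc(C=O)c(OCc2ccccc2)c1OCc1ccccc1 | intermediate
5 | (Z)-6-(benzyloxy)-2-[2,3-bis(benzyloxy)-4-methoxybenzylidene]-1-benzofuran-3(2H)-one | COc1ccc(/C=C2\Oc3cc(OCc4ccccc4)ccc3C2=O)c(OCc2ccccc2)c1OCc1ccccc1 | intermediate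
6 | 6-(benzyloxy)-3'-[2,3-bis(benzyloxy)-4-methoxyphenyl]-3H-spiro[1-benzofuran-2,2'-oxiran]-3-one (racemic) | COc1ccc(C2OC23Oc4cc(OCc5ccccc5)ccc4C3=O)c(OCc2ccccc2)c1OCc1ccccc1 | intermediate
7 | 7-(benzyloxy)-3-[2,3-bis(benzyloxy)-4-methoxyphenyl]chromane-2,4-dione (racemic keto tautomer) | COc1ccc(C2C(=O)c3ccc(OCc4ccccc4)cc3OC2=O)c(OCc2ccccc2)c1OCc1ccccc1 | intermediate (not isolated)
8 | 7-(benzyloxy)-3-[2,3-bis(benzyloxy)-4-methoxyphenyl]-4-hydroxy-2H-chromen-2-one | COc1ccc(C2=C(O)c3ccc(OCc4ccccc4)cc3OC2=O)c(OCc2ccccc2)c1OCc1ccccc1 | intermediate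
9 | 7-(benzyloxy)-3-[2,3-bis(benzyloxy)-4-methoxyphenyl]-2H-chromene | COc1ccc(C2=Cc3ccc(OCc4ccccc4)cc3OC2)c(OCc2ccccc2)c1OCc1ccccc1 | intermediate
10 | [(3R,4S)-7-(benzyloxy)-3-[2,3-bis(benzyloxy)-4-methoxyphenyl]chroman-4-yl][(1S,2R,3S,5S)-isopinocampheyl]borane | COc1ccc([C@@H]2COc3cc(OCc4ccccc4)ccc3[C@H]2B[C@H]2C[C@H]3C[C@@H]([C@@H]2C)C3(C)C)c(OCc2ccccc2)c1OCc1ccccc1 | intermediate (not isolated)
11 | (3R,4S)-7-(benzyloxy)-3-[2,3-bis(benzyloxy)-4-methoxyphenyl]chroman-4-ol (3,4-trans) | COc1ccc([C@@H]2COc3cc(OCc4ccccc4)ccc3[C@H]2O)c(OCc2ccccc2)c1OCc1ccccc1 | intermediate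
12 | 3-bromo-5-methoxyphenol | COc1cc(O)cc(Br)c1 | starting material
13 | (3-bromo-5-methoxyphenoxy)triisopropylsilane | COc1cc(Br)cc(O[Si](C(C)C)(C(C)C)C(C)C)c1 | intermediate
14 | 7-hydroxychroman-4-one | O=C1CCOc2cc(O)ccc21 | starting material
15 | 4-oxochroman-7-yl pivalate | CC(C)(C)C(=O)Oc1ccc2C(=O)CCOc2c1 | intermediate
16 | 3-{3-methoxy-5-[(triisopropylsilyl)oxy]phenyl}-4-oxochroman-7-yl pivalate (racemic) | COc1cc(O[Si](C(C)C)(C(C)C)C(C)C)cc(c1)C1COc2cc(OC(=O)C(C)(C)C)ccc2C1=O | intermediate
17 | (3R,4R)-4-hydroxy-3-{3-methoxy-5-[(triisopropylsilyl)oxy]phenyl}chroman-7-yl pivalate (3,4-cis) | COc1cc(O[Si](C(C)C)(C(C)C)C(C)C)cc(c1)[C@@H]1COc2cc(OC(=O)C(C)(C)C)ccc2[C@@H]1O | intermediate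
18 | (3R)-3-{3-methoxy-5-[(triisopropylsilyl)oxy]phenyl}chroman-7-yl pivalate | COc1cc(O[Si](C(C)C)(C(C)C)C(C)C)cc(c1)[C@@H]1COc2cc(OC(=O)C(C)(C)C)ccc2C1 | intermediate
19 | (3R)-7-(benzyloxy)-3-[2,3-bis(benzyloxy)-4-methoxyphenyl]chroman-4-ylium | COc1ccc([C@@H]2COc3cc(OCc4ccccc4)ccc3[CH+]2)c(OCc2ccccc2)c1OCc1ccccc1 | intermediate (not isolated)
20 | (3R,4S)-7-(benzyloxy)-3-[2,3-bis(benzyloxy)-4-methoxyphenyl]-4-{2-methoxy-6-[(3R)-7-(pivaloyloxy)chroman-3-yl]-4-[(triisopropylsilyl)oxy]phenyl}chroman | COc1ccc([C@@H]2COc3cc(OCc4ccccc4)ccc3[C@H]2c2c(OC)cc(O[Si](C(C)C)(C(C)C)C(C)C)cc2[C@@H]2COc3cc(OC(=O)C(C)(C)C)ccc3C2)c(OCc2ccccc2)c1OCc1ccccc1 | intermediate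
21 | (3R,4S)-7-(benzyloxy)-3-[2,3-bis(benzyloxy)-4-methoxyphenyl]-4-{4-hydroxy-2-[(3R)-7-hydroxychroman-3-yl]-6-methoxyphenyl}chroman | COc1ccc([C@@H]2COc3cc(OCc4ccccc4)ccc3[C@H]2c2c(OC)cc(O)cc2[C@@H]2COc3cc(O)ccc3C2)c(OCc2ccccc2)c1OCc1ccccc1 | intermediate
22 | (3R,4S)-3-(2,3-dihydroxy-4-methoxyphenyl)-4-{4-hydroxy-2-[(3R)-7-hydroxychroman-3-yl]-6-methoxyphenyl}chroman-7-ol | COc1ccc([C@@H]2COc3cc(O)ccc3[C@H]2c2c(OC)cc(O)cc2[C@@H]2COc3cc(O)ccc3C2)c(O)c1O | target

**Total step count:** 15. **Longest linear sequence:** 9 (steps 1, 3, 4, 5, 6, 7, 13, 14, 15).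

**Steps most likely to fail**

Step 13. Bond formation at the ring-D carbon that is flanked by OMe and the chromanyl group may be slower than loss of H3 from cation 19 (which erases C3 and drains material into the chromene) or than alkylation at other arene positions (loss of site control, oligomerisation). Fallback (polarity reversed, site fixed by a halogen): it sets out from 11 and 18 and returns at 20. SOCl2, pyridine, CH2Cl2, −20 °C should convert 11 into the C4 chloride F1 (configuration at C4 immaterial). Zn dust, LiCl, THF, rt should then insert into the C–Cl bond to give the benzylic zinc chloride F2. Separately, N-iodosuccinimide (TFA cat., MeCN, 0 °C) should iodinate 18 at C2 of ring D (para to the silyloxy group, ortho to OMe) to give the aryl iodide F3. Negishi coupling of F2 with F3 (Pd(OAc)2, SPhos, THF, 50 °C) should give 20; the configurationally labile benzylic metal centre should settle trans to ring B before the C–C bond forms.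

Step 7. Facial discrimination by the isopinocampheyl group on this stilbene-like, ortho-substituted trisubstituted alkene may be incomplete or of the opposite sense. Fallback (dynamic kinetic resolution in place of reagent control): it sets out from 11 of whatever enantiomeric purity (the racemate from BH3·THF serves equally) and returns at 20. Dess–Martin periodinane, CH2Cl2, rt should give the isoflavanone F4, whose C3 is configurationally labile. RuCl(p-cymene)[(R,R)-TsDPEN], HCO2H–Et3N, 40 °C should reduce it with dynamic kinetic resolution to the cis-(3R,4R)-alcohol F5. F5 takes the place of 11 in step 13, gives the same cation 19 and hence 20.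

Step 5. Ionisation at the spiro carbon (followed by hydride or aryl shift), migration of the aryloxy oxygen in place of the acyl carbon, or Lewis-acid debenzylation may divert the epoxide. Fallback (a different one-carbon ring expansion, by halocarbene insertion into the furan ring): it sets out from 2 and 4 and returns at 9. NaBH4, MeOH, 0 °C should reduce 2 to the carbinol F6, and TsOH (cat.), toluene, 80 °C should dehydrate it to 6-(benzyloxy)benzofuran F7. Aldehyde 4 should give the nitrile F8 (I2, aq. NH3, THF), then the amidinium chloride F9 (LiN(SiMe3)2, THF; then HCl) and the 3-aryl-3-chlorodiazirine F10 (NaOCl, LiCl, DMSO). Warming F10 with F7 (Na2CO3, MeCN, 50 °C) should release the arylchlorocarbene, which adds to the furan C2=C3 bond. Cyclopropyl-to-allyl cation opening across the ring-fusion bond (Ciamician–Dennstedt-type carbon insertion) should give the isoflavylium chloride F11, in which the furan ring has again become the pyran ring. NaBH4, THF–MeOH, −20 °C should then add hydride at C2 to give 9.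

**Further compounds**

F1 | step 13 | (3R)-7-(benzyloxy)-3-[2,3-bis(benzyloxy)-4-methoxyphenyl]-4-chlorochroman (C4 epimers) | COc1ccc([C@@H]2COc3cc(OCc4ccccc4)ccc3C2Cl)c(OCc2ccccc2)c1OCc1ccccc1
F2 | step 13 | [(3R)-7-(benzyloxy)-3-[2,3-bis(benzyloxy)-4-methoxyphenyl]chroman-4-yl]zinc chloride | COc1ccc([C@@H]2COc3cc(OCc4ccccc4)ccc3C2[Zn]Cl)c(OCc2ccccc2)c1OCc1ccccc1
F3 | step 13 | (3R)-3-{2-iodo-3-methoxy-5-[(triisopropylsilyl)oxy]phenyl}chroman-7-yl pivalate | COc1cc(O[Si](C(C)C)(C(C)C)C(C)C)cc(c1I)[C@@H]1COc2cc(OC(=O)C(C)(C)C)ccc2C1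
F4 | step 7 | 7-(benzyloxy)-3-[2,3-bis(benzyloxy)-4-methoxyphenyl]chroman-4-one (racemic) | COc1ccc(C2COc3cc(OCc4ccccc4)ccc3C2=O)c(OCc2ccccc2)c1OCc1ccccc1
F5 | step 7 | (3R,4R)-7-(benzyloxy)-3-[2,3-bis(benzyloxy)-4-methoxyphenyl]chroman-4-ol (3,4-cis) | COc1ccc([C@@H]2COc3cc(OCc4ccccc4)ccc3[C@@H]2O)c(OCc2ccccc2)c1OCc1ccccc1
F6 | step 5 | 6-(benzyloxy)-2,3-dihydro-1-benzofuran-3-ol (racemic) | OC1COc2cc(OCc3ccccc3)ccc21
F7 | step 5 | 6-(benzyloxy)-1-benzofuran | c1cc2ccc(OCc3ccccc3)cc2o1
F8 | step 5 | 2,3-bis(benzyloxy)-4-methoxybenzonitrile | COc1ccc(C#N)c(OCc2ccccc2)c1OCc1ccccc1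
F9 | step 5 | 2,3-bis(benzyloxy)-4-methoxybenzamidinium chloride | COc1ccc(C(N)=[NH2+])c(OCc2ccccc2)c1OCc1ccccc1.[Cl-]
F10 | step 5 | 3-[2,3-bis(benzyloxy)-4-methoxyphenyl]-3-chloro-3H-diazirine | COc1ccc(C2(Cl)N=N2)c(OCc2ccccc2)c1OCc1ccccc1
F11 | step 5 | 7-(benzyloxy)-3-[2,3-bis(benzyloxy)-4-methoxyphenyl]chromenylium chloride | COc1ccc(-c2c[o+]c3cc(OCc4ccccc4)ccc3c2)c(OCc2ccccc2)c1OCc1ccccc1.[Cl-]
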